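## Retrosynthetic overview
1. Target 30 comes from desilylation of 29. The C1–C15 bond and the C15 carbinol are made by a stereospecific 1,2-metallate shift between macrocyclic secondary boronate 21 and lithiated benzoate 26, followed by C–B oxidation.
2. The only ring, the 14-membered carbocycle, is formed in step 9. Vinyl ate complex 20 undergoes a palladium-induced 1,2-shift of C14 from boron to C1, then C2–C3 closure. This sets C1.
3. Linear precursor 18 comes from aldol–elimination (C7=C8) of ester 7 with aldehyde 12, followed by reduction and silylation.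
4. Ester 7 comes from syn-carboalumination of 4-bromobut-1-yne, Negishi coupling and borylation. Aldehyde 12 comes from net anti-carboalumination of pent-4-yn-1-ol and oxidation.
5. Benzoate 25 comes from (S)-hex-5-en-2-ol by Mitsunobu inversion and cross metathesis.

Assumption 1: the SMILES is read literally. Locants: C1 is the ring CH, and C2 to C14 run round the ring through the Z alkene first. C15 is the carbinol carbon. This gives 1R, 15R, C3=C4 Z, C7=C8 E (CH2OH trans to C6, ring carbons cis) and C11=C12 E.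
Assumption 2: the MandyPhos antipode named in step 9 is taken to give (R)-21 by analogy with intermolecular cases. The other antipode is equally available.

## Route

Step 1
Reactants: 1 4-bromobut-1-yne
Product: 3 (E)-4-bromo-1-iodo-2-methylbut-1-ene, via alkenylalane 2 (not isolated)
Conditions: Me3Al (2 equiv), Cp2ZrCl2 (20 mol %), CH2Cl2, 0 °C to rt; then I2, THF, −30 °C
Reagents that add atoms: trimethylaluminium C[Al](C)C; iodine II
Why: Negishi zirconium-catalysed carboalumination adds Me and Al syn with Al on the terminal carbon and iodinolysis goes with retention, so the E geometry of C11=C12 is fixed while the primary bromide survives because the neutral alane is too weak a nucleophile to cyclise.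

Step 2
Reactants: 3 (E)-4-bromo-1-iodo-2-methylbut-1-ene; 4 methyl 4-bromobutanoate
Product: 6 methyl (E)-8-bromo-6-methyloct-5-enoate, via alkylzinc bromide 5 (not isolated)
Conditions: 4, Zn dust, I2 (5 mol %), DMA, 80 °C; then 3, PdCl2(dppf) (2 mol %), THF, rt
Reagents that add atoms: none
Why: Negishi sp3–sp2 cross-coupling, in which zerovalent palladium inserts only into the alkenyl C–I bond at rt (alkyl bromide and ester are inert) and couples with retention to form C10–C11.

Step 3
Reactants: 6 methyl (E)-8-bromo-6-methyloct-5-enoate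
Product: 7 methyl (E)-6-methyl-8-(4,4,5,5-tetramethyl-1,3,2-dioxaborolan-2-yl)oct-5-enoate
Conditions: B2pin2 (1.5 equiv), CuI (10 mol %), PPh3 (13 mol %), LiOMe (2 equiv), DMF, rt
Reagents that add atoms: bis(pinacolato)diboron CC1(C)OB(OC1(C)C)B2OC(C)(C)C(C)(C)O2
Why: Copper-catalysed borylation of a primary alkyl bromide tolerates esters and trisubstituted alkenes, and LiOMe matches the methyl ester so no ester exchange occurs.

Step 4
Reactants: 8 pent-4-yn-1-ol
Product: 11 (Z)-5-bromo-4-methylpent-4-en-1-ol, via syn-adduct alane 9 (not isolated), via chelated Z-alane 10 (not isolated)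
Conditions: Me3Al (3 equiv), Cp2ZrCl2 (25 mol %), ClCH2CH2Cl, rt, 18 h; reflux, 72 h; then NBS, THF, −78 to 0 °C
Reagents that add atoms: trimethylaluminium C[Al](C)C; N-bromosuccinimide O=C1CCC(=O)N1Br
Why: Negishi carboalumination followed by chelation-driven thermal isomerisation of the alkenylalane (net anti-carbometalation, the aluminium alkoxide drawing Al to the side of the chain) and brominolysis with retention sets the Z geometry of C3=C4.

Step 5
Reactants: 11 (Z)-5-bromo-4-methylpent-4-en-1-ol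
Product: 12 (Z)-5-bromo-4-methylpent-4-enal
Conditions: TEMPO (10 mol %), PhI(OAc)2 (1.1 equiv), CH2Cl2, rt
Reagents that add atoms: none
Why: Oxoammonium (TEMPO) oxidation stops at the aldehyde and leaves the alkenyl bromide untouched.

Step 6
Reactants: 7 methyl (E)-6-methyl-8-(4,4,5,5-tetramethyl-1,3,2-dioxaborolan-2-yl)oct-5-enoate; 12 (Z)-5-bromo-4-methylpent-4-enal
Product: 16 methyl (2E,6Z)-7-bromo-6-methyl-2-[(3E)-4-methyl-6-(4,4,5,5-tetramethyl-1,3,2-dioxaborolan-2-yl)hex-3-en-1-yl]hepta-2,6-dienoate, via lithium enolate 13 (not isolated), via lithium aldolate 14 (not isolated), via mesylate 15 (not isolated)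
Conditions: LDA, THF, −78 °C; 12; then MsCl, −78 to 0 °C; then DBU, rt
Reagents that add atoms: none
Why: Ester-enolate aldol addition, in-flask mesylation and DBU-induced E1cB elimination funnel both aldol diastereomers to the more stable E enoate (CO2Me trans to C6, C6 cis to C9), and Bpin and the alkenyl bromide are inert to these bases.

Step 7
Reactants: 16 methyl (2E,6Z)-7-bromo-6-methyl-2-[(3E)-4-methyl-6-(4,4,5,5-tetramethyl-1,3,2-dioxaborolan-2-yl)hex-3-en-1-yl]hepta-2,6-dienoate
Product: 17 (2E,6Z)-7-bromo-6-methyl-2-[(3E)-4-methyl-6-(4,4,5,5-tetramethyl-1,3,2-dioxaborolan-2-yl)hex-3-en-1-yl]hepta-2,6-dien-1-ol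
Conditions: iBu2AlH (2.5 equiv), CH2Cl2, −78 °C; Rochelle salt work-up
Reagents that add atoms: none
Why: 1,2-Reduction of the enoate by iBu2AlH at low temperature gives the allylic alcohol without touching the alkyl Bpin, the alkenyl bromide or the alkene geometry.

Step 8
Reactants: 17 (2E,6Z)-7-bromo-6-methyl-2-[(3E)-4-methyl-6-(4,4,5,5-tetramethyl-1,3,2-dioxaborolan-2-yl)hex-3-en-1-yl]hepta-2,6-dien-1-ol
Product: 18 2-[(3E,7E,11Z)-12-bromo-7-{[(tert-butyldimethylsilyl)oxy]methyl}-3,11-dimethyldodeca-3,7,11-trien-1-yl]-4,4,5,5-tetramethyl-1,3,2-dioxaborolane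
Conditions: TBSCl, imidazole, CH2Cl2, rt
Reagents that add atoms: tert-butyldimethylsilyl chloride CC(C)(C)[Si](C)(C)Cl
Why: Standard silyl ether protection masks the only acidic proton before the two organometallic steps.

Step 9
Reactants: 18 2-[(3E,7E,11Z)-12-bromo-7-{[(tert-butyldimethylsilyl)oxy]methyl}-3,11-dimethyldodeca-3,7,11-trien-1-yl]-4,4,5,5-tetramethyl-1,3,2-dioxaborolane; 19 vinylmagnesium chloride
Product: 21 2-[(1R,3Z,7E,11E)-8-{[(tert-butyldimethylsilyl)oxy]methyl}-4,12-dimethylcyclotetradeca-3,7,11-trien-1-yl]-4,4,5,5-tetramethyl-1,3,2-dioxaborolane, via vinyl ate complex 20 (not isolated)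
Conditions: 19 (1.1 equiv), NaOTf (3 equiv), THF, 0 °C to rt; then syringe-pump addition (16 h) to Pd(OAc)2 (5 mol %), (Rp,Rp)-MandyPhos [1,1'-bis{bis(4-methoxy-3,5-dimethylphenyl)phosphino}-2,2'-bis{(S)-(dimethylamino)(phenyl)methyl}ferrocene] (6 mol %), THF, 60 °C, final 2 mM
Reagents that add atoms: none
Why: Proposed new method: a macrocyclising enantioselective conjunctive cross-coupling in which zerovalent palladium inserts into C3–Br with retention, NaOTf strips bromide so the cationic divalent alkenylpalladium binds the vinyl group of its own boronate terminus (16-membered chelate), this π-activation triggers the anti 1,2-shift of C14 from boron to C1 (contraction to a 15-membered palladacycle, C1 set as R in the chiral ligand pocket), and C2–C3 reductive elimination, faster than β-hydride elimination with this ligand, expels palladium to leave the 14-membered ring; the closest known reaction type is the intermolecular Pd/MandyPhos three-component conjunctive coupling of vinylboron ate complexes with aryl or alkenyl bromides and triflates, which has not been used to close a ring, and slow addition keeps the ate complex dilute enough to disfavour oligomers.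

Step 10
Reactants: 22 (S)-hex-5-en-2-ol
Product: 23 (R)-hex-5-en-2-yl 2,4,6-triisopropylbenzoate
Conditions: 2,4,6-triisopropylbenzoic acid, PPh3, DIAD, THF, 0 °C to rt
Reagents that add atoms: 2,4,6-triisopropylbenzoic acid CC(C)c1cc(C(C)C)c(C(=O)O)c(C(C)C)c1
Why: Mitsunobu esterification (SN2, clean inversion) turns the S alcohol into the R benzoate, whose hindered aryl group later directs lithiation and shields the carbonyl.

Step 11
Reactants: 23 (R)-hex-5-en-2-yl 2,4,6-triisopropylbenzoate; 24 2-methylbut-2-ene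
Product: 25 (R)-6-methylhept-5-en-2-yl 2,4,6-triisopropylbenzoate
Conditions: second-generation Grubbs catalyst RuCl2(=CHPh)(PCy3)(H2IMes) (2 mol %), 24 (excess), CH2Cl2, 40 °C, sealed tube
Reagents that add atoms: none
Why: Olefin cross metathesis of a terminal alkene with excess 2-methylbut-2-ene gives the prenyl-type trisubstituted alkene, releases propene and does not touch the stereocentre.

Step 12
Reactants: 21 2-[(1R,3Z,7E,11E)-8-{[(tert-butyldimethylsilyl)oxy]methyl}-4,12-dimethylcyclotetradeca-3,7,11-trien-1-yl]-4,4,5,5-tetramethyl-1,3,2-dioxaborolane; 25 (R)-6-methylhept-5-en-2-yl 2,4,6-triisopropylbenzoate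
Product: 29 (2R)-2-[(1R,3Z,7E,11E)-8-{[(tert-butyldimethylsilyl)oxy]methyl}-4,12-dimethylcyclotetradeca-3,7,11-trien-1-yl]-6-methylhept-5-en-2-ol, via lithiated benzoate 26 (not isolated), via boronate complex 27 (not isolated), via tertiary boronic ester 28 (not isolated)
Conditions: 25 (1.5 equiv), sBuLi (1.4 equiv), TMEDA, CPME, −60 °C, 2 h; 21, −60 °C, 1 h, then 50 °C, 16 h; then NaOH, H2O2, THF, 0 °C to rt
Reagents that add atoms: hydrogen peroxide OO
Why: Lithiation–borylation, in which directed deprotonation and B–C bond formation both go with retention, the stereospecific 1,2-metallate shift moves C1 from boron to C15 anti to the leaving benzoate (retention at C1, inversion at C15) and C–B oxidation goes with retention, so 15R is set under reagent control and the minor C1 antipode of 21 is removed as a diastereomer.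

Step 13
Reactants: 29 (2R)-2-[(1R,3Z,7E,11E)-8-{[(tert-butyldimethylsilyl)oxy]methyl}-4,12-dimethylcyclotetradeca-3,7,11-trien-1-yl]-6-methylhept-5-en-2-ol
Product: 30 (2R)-2-[(1R,3Z,7E,11E)-8-(hydroxymethyl)-4,12-dimethylcyclotetradeca-3,7,11-trien-1-yl]-6-methylhept-5-en-2-ol
Conditions: TBAF, THF, rt
Reagents that add atoms: none
Why: Fluoride desilylation frees the primary allylic alcohol under conditions that affect neither the alkenes nor the tertiary carbinol.

## Compound list
1 | 4-bromobut-1-yne | C#CCCBr | starting material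
2 | (E)-(4-bromo-2-methylbut-1-en-1-yl)dimethylalane | C[Al](C)/C=C(\C)CCBr | intermediate
3 | (E)-4-bromo-1-iodo-2-methylbut-1-ene | BrCC/C(C)=C/I | intermediate
4 | methyl 4-bromobutanoate | COC(=O)CCCBr | starting material
5 | (4-methoxy-4-oxobutyl)zinc bromide | COC(=O)CCC[Zn]Br | intermediate
6 | methyl (E)-8-bromo-6-methyloct-5-enoate | COC(=O)CCC/C=C(\C)CCBr | intermediate
7 | methyl (E)-6-methyl-8-(4,4,5,5-tetramethyl-1,3,2-dioxaborolan-2-yl)oct-5-enoate | COC(=O)CCC/C=C(\C)CCB1OC(C)(C)C(C)(C)O1 | intermediate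
8 | pent-4-yn-1-ol | C#CCCCO | starting material
9 | (E)-alkenylalane, syn adduct, O-dimethylaluminium alkoxide | C[Al](C)/C=C(\C)CCCO[Al](C)C | intermediate
10 | (Z)-alkenylalane, O-to-Al chelated isomer of 9 | C[Al](C)/C=C(/C)CCCO[Al](C)C | intermediate
11 | (Z)-5-bromo-4-methylpent-4-en-1-ol | Br/C=C(/C)CCCO | intermediate
12 | (Z)-5-bromo-4-methylpent-4-enal | Br/C=C(/C)CCC=O | intermediate
13 | lithium enolate of 7 | COC(O[Li])=CCC/C=C(\C)CCB1OC(C)(C)C(C)(C)O1 | intermediate
14 | lithium aldolate of 7 and 12 (diastereomer mixture) | COC(=O)C(CC/C=C(\C)CCB1OC(C)(C)C(C)(C)O1)C(O[Li])CC/C(C)=C\Br | intermediate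
15 | β-mesyloxy ester (diastereomer mixture) | COC(=O)C(CC/C=C(\C)CCB1OC(C)(C)C(C)(C)O1)C(OS(C)(=O)=O)CC/C(C)=C\Br | intermediate
16 | methyl (2E,6Z)-7-bromo-6-methyl-2-[(3E)-4-methyl-6-(pinacolboryl)hex-3-en-1-yl]hepta-2,6-dienoate | Br/C=C(/C)CC/C=C(/C(=O)OC)CC/C=C(\C)CCB1OC(C)(C)C(C)(C)O1 | intermediate
17 | (2E,6Z)-7-bromo-6-methyl-2-[(3E)-4-methyl-6-(pinacolboryl)hex-3-en-1-yl]hepta-2,6-dien-1-ol | Br/C=C(/C)CC/C=C(/CO)CC/C=C(\C)CCB1OC(C)(C)C(C)(C)O1 | intermediate
18 | 2-[(3E,7E,11Z)-12-bromo-7-{[(tert-butyldimethylsilyl)oxy]methyl}-3,11-dimethyldodeca-3,7,11-trien-1-yl]-4,4,5,5-tetramethyl-1,3,2-dioxaborolane | Br/C=C(/C)CC/C=C(/CO[Si](C)(C)C(C)(C)C)CC/C=C(\C)CCB1OC(C)(C)C(C)(C)O1 | intermediate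
19 | vinylmagnesium chloride | C=C[Mg]Cl | starting material
20 | sodium vinyl(alkyl)pinacolatoborate from 18 | Br/C=C(/C)CC/C=C(/CO[Si](C)(C)C(C)(C)C)CC/C=C(\C)CC[B-]1(C=C)OC(C)(C)C(C)(C)O1.[Na+] | intermediate
21 | 2-[(1R,3Z,7E,11E)-8-{[(tert-butyldimethylsilyl)oxy]methyl}-4,12-dimethylcyclotetradeca-3,7,11-trien-1-yl]-4,4,5,5-tetramethyl-1,3,2-dioxaborolane | CC1(C)OB(OC1(C)C)[C@H]2C/C=C(/C)CC/C=C(/CO[Si](C)(C)C(C)(C)C)CC/C=C(\C)CC2 | intermediate
22 | (S)-hex-5-en-2-ol | C=CCC[C@H](C)O | starting material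
23 | (R)-hex-5-en-2-yl 2,4,6-triisopropylbenzoate | C=CCC[C@@H](C)OC(=O)c1c(C(C)C)cc(C(C)C)cc1C(C)C | intermediate
24 | 2-methylbut-2-ene | CC=C(C)C | starting material
25 | (R)-6-methylhept-5-en-2-yl 2,4,6-triisopropylbenzoate | CC(C)=CCC[C@@H](C)OC(=O)c1c(C(C)C)cc(C(C)C)cc1C(C)C | intermediate
26 | (R)-2-lithio-6-methylhept-5-en-2-yl 2,4,6-triisopropylbenzoate | CC(C)=CCC[C@@]([Li])(C)OC(=O)c1c(C(C)C)cc(C(C)C)cc1C(C)C | intermediate
27 | lithium boronate complex of 21 and 26 | CC(C)=CCC[C@@]([B-]1(OC(C)(C)C(C)(C)O1)[C@H]2C/C=C(/C)CC/C=C(/CO[Si](C)(C)C(C)(C)C)CC/C=C(\C)CC2)(C)OC(=O)c3c(C(C)C)cc(C(C)C)cc3C(C)C.[Li+] | intermediate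
28 | tertiary boronic ester, 1R and 15S by CIP (boron ranks lowest; same spatial arrangement as 29) | CC(C)=CCC[C@@](C)(B1OC(C)(C)C(C)(C)O1)[C@H]2C/C=C(/C)CC/C=C(/CO[Si](C)(C)C(C)(C)C)CC/C=C(\C)CC2 | intermediate
29 | (2R)-2-[(1R,3Z,7E,11E)-8-{[(tert-butyldimethylsilyl)oxy]methyl}-4,12-dimethylcyclotetradeca-3,7,11-trien-1-yl]-6-methylhept-5-en-2-ol | CC(C)=CCC[C@@](C)(O)[C@H]1C/C=C(/C)CC/C=C(/CO[Si](C)(C)C(C)(C)C)CC/C=C(\C)CC1 | intermediate
30 | (2R)-2-[(1R,3Z,7E,11E)-8-(hydroxymethyl)-4,12-dimethylcyclotetradeca-3,7,11-trien-1-yl]-6-methylhept-5-en-2-ol (CNP0298167.2) | CC(C)=CCC[C@@](C)(O)[C@H]1C/C=C(/C)CC/C=C(/CO)CC/C=C(\C)CC1 | target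

## Step count and risks
Total steps: 13. Longest linear sequence: 9 (steps 1, 2, 3, 6, 7, 8, 9, 12, 13).

**Step 9 (proposed new step).**
- Risks: oligomerisation, direct vinyl transfer to palladium, or low er in the macrocyclic setting.
- The fallback uses known chemistry. It sets out from 18 and comes back at 21.
- Ate complex 20 is made as before but treated with I2 and then NaOMe (Zweifel vinylation). This gives (1Z,5E,9E)-1-bromo-6-{[(tert-butyldimethylsilyl)oxy]methyl}-2,10-dimethyltetradeca-1,5,9,13-tetraene F1.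
- Enantioselective diboration of the single monosubstituted alkene (Pt(dba)3, TADDOL-derived phenylphosphonite, B2pin2, THF, 60 °C) sets C1 and gives the (S)-1,2-bis(boronate) F2.
- A site-selective Suzuki–Miyaura coupling follows (Pd(OAc)2, RuPhos, KOH, THF/H2O, 70 °C). It is run at high dilution, like B-alkyl Suzuki macrocyclisations. It joins only the neighbour-activated primary C2 boronate to the C3 bromide and delivers 21.

**Step 12.**
- Risks: the hindered secondary pinacol boronate may form the ate complex slowly with the tertiary carbenoid, or the complex may migrate poorly.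
- The fallback sets out from 21 and comes back at 29.
- Zweifel-type coupling with 1-ethoxyvinyllithium (I2, NaOMe; retention at C1) gives the 1-ethoxyvinyl macrocycle F3.
- Oxalic acid on wet silica hydrolyses it to the (1R)-methyl ketone F4.
- Catalyst-controlled asymmetric Corey–Chaykovsky epoxidation gives the (S)-2-methyl-2-macrocyclyl oxirane F5. The reagents are dimethyloxosulfonium methylide with LaLi3(binaphthoxide)3 and a triarylphosphine oxide, using the BINOL antipode matched to 15R.
- AllylMgCl with CuI (10 mol %) opens the CH2 terminus to give the but-3-enyl carbinol F6.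
- Cross metathesis with 24 under the conditions of step 11 gives 29.

**Step 6.**
- Risks: an incomplete telescoped mesylation–elimination, or an E/Z ratio too low to purify.
- The fallback sets out from 7 (with 12) and comes back at 16.
- Enolate 13 is C-phosphinylated with ClP(OEt)2 and air-oxidised to the α-(diethoxyphosphoryl) ester F7.
- Horner–Wadsworth–Emmons olefination with 12 (NaH, THF, 0 °C) then gives 16 as the major E isomer.

## Further compounds
F1 | step 9 | (1Z,5E,9E)-1-bromo-6-{[(tert-butyldimethylsilyl)oxy]methyl}-2,10-dimethyltetradeca-1,5,9,13-tetraene | Br/C=C(/C)CC/C=C(/CO[Si](C)(C)C(C)(C)C)CC/C=C(\C)CCC=C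
F2 | step 9 | (S)-1,2-bis(boronate): 2,2'-[(2S,5E,9E,13Z)-14-bromo-9-{[(tert-butyldimethylsilyl)oxy]methyl}-5,13-dimethyltetradeca-5,9,13-triene-1,2-diyl]bis(4,4,5,5-tetramethyl-1,3,2-dioxaborolane) | Br/C=C(/C)CC/C=C(/CO[Si](C)(C)C(C)(C)C)CC/C=C(\C)CC[C@@H](B1OC(C)(C)C(C)(C)O1)CB2OC(C)(C)C(C)(C)O2
F3 | step 12 | 1-ethoxyvinyl macrocycle (21 with C(OEt)=CH2 in place of Bpin, 1R) | C=C(OCC)[C@H]1C/C=C(/C)CC/C=C(/CO[Si](C)(C)C(C)(C)C)CC/C=C(\C)CC1
F4 | step 12 | (1R)-methyl ketone: 1-[(1R,3Z,7E,11E)-8-{[(tert-butyldimethylsilyl)oxy]methyl}-4,12-dimethylcyclotetradeca-3,7,11-trien-1-yl]ethan-1-one | CC(=O)[C@H]1C/C=C(/C)CC/C=C(/CO[Si](C)(C)C(C)(C)C)CC/C=C(\C)CC1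
F5 | step 12 | (S)-2-methyl-2-macrocyclyl oxirane | C[C@@]1(CO1)[C@H]2C/C=C(/C)CC/C=C(/CO[Si](C)(C)C(C)(C)C)CC/C=C(\C)CC2
F6 | step 12 | but-3-enyl carbinol: (2R)-2-[(1R,3Z,7E,11E)-8-{[(tert-butyldimethylsilyl)oxy]methyl}-4,12-dimethylcyclotetradeca-3,7,11-trien-1-yl]hex-5-en-2-ol | C=CCC[C@@](C)(O)[C@H]1C/C=C(/C)CC/C=C(/CO[Si](C)(C)C(C)(C)C)CC/C=C(\C)CC1
F7 | step 6 | α-(diethoxyphosphoryl) ester: methyl (E)-2-(diethoxyphosphoryl)-6-methyl-8-(4,4,5,5-tetramethyl-1,3,2-dioxaborolan-2-yl)oct-5-enoate | CCOP(=O)(OCC)C(CC/C=C(\C)CCB1OC(C)(C)C(C)(C)O1)C(=O)OC
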